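The constants used here come from no measurement, and the outcome is calculated.

The target forms when electrophile meets nucleophile in solution, and here the nucleophile arrives as a solid.

| setting | violet | red |
|---|---|---|
| electrophile | 0.23 M (fed, over 4.0 min) | 0.23 M (fed, over 4.0 min) |
| free base | 0.230 M | 0.300 M |
| solid nucleophile | 0.242 M | 0.242 M |
| time | 20 min | 20 min |
| remark | the fed solution adds 0.10 times the starting volume | the fed solution adds 0.10 times the starting volume |

* part of the electrophile that has reacted at the end, violet
* part of the electrophile that has reacted at the end, red
* what raising the concentration of free base from its lowest to its highest value here does to the part of the electrophile that has reacted (changes below 5 percentage points count as none) (it rises / no change / it falls)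

- acid set free is meant together with its idle adduct
- for a step with 2 of a species take k times the square, and two of it per event
- every charge counts on the volume at the start, and the solution that is fed holds the whole dose
- solid, in amounts per volume of the solution: solid nucleophile
- at the start none of the solid nucleophile is in solution
- run time (violet): 20 min

    acid set free + free base ⇌ salt of the base, settled at all times (K1 = 11 M⁻¹)
    2 free base → self-condensation product (k2 = 0.0060 M⁻¹ s⁻¹)
    acid set free + free base ⇌ idle adduct, settled at all times (K3 = 4.3 M⁻¹)
    nucleophile + acid set free ⇌ protonated nucleophile, settled at all times (K4 = 5600 M⁻¹)
    solid nucleophile ⇌ nucleophile, rate k5*(cs5 - [nucleophile]) while solid is left; crystals form when [nucleophile] > cs5 (cs5 = 14 mM, k5 = 0.027 s⁻¹)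
    electrophile + nucleophile → acid set free + target (k6 = 0.018 M⁻¹ s⁻¹)

I began by balancing the charges. If each target event uses one nucleophile and the acid it sets free takes a second, the 0.242 M of solid nucleophile covers 0.121 M of electrophile, less than the 0.23 M charged, so by that count the nucleophile is the limiting reagent. Two numbers seemed not to fit. In violet, the nucleophile's half-life by the target step, with the whole electrophile charge present at once, is 2.8 min, so a run of 20 min looked finished. Yet the solid dissolves only towards a solubility of 14 mM, far below its charge.

I cleared this with a balance on dissolved nucleophile. I kept the same count of two nucleophile per target event as an assumption. With the fed electrophile diluted to 0.209 M, dissolution matches that loss: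

0.027 s⁻¹ · (14 mM − c(nucleophile)) = 2 · 0.018 M⁻¹ s⁻¹ · 0.209 M · c(nucleophile)

c(nucleophile) = 10.9 mM

This is the standing level of dissolved nucleophile, the concentration the electrophile really meets. The assumption held: the nucleophile's binding term is 61.3, against 4.59 for the free base at red's full charge. So I put no free-base term in the balance.

The level settles within 29.0 s, so the electrophile decays as a pseudo-first-order species. Counting the steady feed from its midpoint:

time constant = 84.6 min, effective time = 18.0 min

part reacted = 19.2%

That uses 0.0883 M of solid, less than the charge, so solid lasts the run. I expected this figure for both flasks.

The forecast gave 20.3% for violet and 20.5% for red, no change, slightly above my figure, holding that “The free base hardly matters because it is far weaker than the nucleophile at taking up acid”.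

The simulation gave 19.7% for violet and 19.7% for red, no change, a change of 0 percentage points.

Red's dissolved nucleophile read 0.0114 M at 20.0 min, and violet's read 0.0114 M, beside my level of 10.9 mM. I then took that level to a neighbouring flask, red read at 12 min. The same time constant of 84.6 min, over an effective 10.0 min, gave 11.2%. That flask held 0.0112 M of nucleophile, and its part of the electrophile reacted came to 11.4%.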